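**Retrosynthetic overview**

1. Target 20 ⇐ tris-benzyl ether 19 by neutral hydrogenolysis, so that no base touches the two cis-2,3 pairs.
2. 19 ⇐ enone 17 by a tin-hydride-triggered radical 1,2-acyl shift. The pyranone ring of unit B (O-1'', C-2'', C-3'', C-4'', C-4a'', C-8a'') grows out of the furanone ring of a 2-aryl-benzofuran-3-one when C-3'' is inserted between C-2'' and C-4''. The same operation sets C-3'', C-2'' and C-3.
3. Enabling feature: C-2'' carries both the ring oxygen O-1'' and the 4-methoxyphenyl ring, so a radical there is strongly stabilised and the C-2''–C-4'' bond of the benzofuranone can break. In addition, C-4(=O)/C-3/C-3''/C-4''(=O) is a 1,4-diketone, so C-3'' is the β-carbon of a C-3 alkylidene enone of unit A.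
4. 17 ⇐ (S)-flavanone 6 + quaternary aldehyde 14 (Mukaiyama aldol, dehydration); 6 ⇐ chromone 4 (asymmetric 1,4-arylation); 14 ⇐ deoxybenzoin 8.
5. Ring order: pyranone of unit A (step 2) → furanone of unit B (step 7) → its expansion to the pyranone of unit B (step 12).

Key step: step 12

Remark: unit A is the 5,7-dihydroxy flavanone (unprimed locants, aryl ring primed), unit B the 5-hydroxy-7-methoxy flavanone (double-primed locants).
Remark: the sense of induction of the pyridine-oxazoline ligand in step 3 is assigned by analogy with β-substituted cyclic enones; should it be opposite, the antipodal ligand is used.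
Remark: 12–14 are racemic and 15–17 are mixtures at the quaternary benzofuranone carbon (15, 16 also at C-3 and the carbinol carbon); step 12 erases or resets all of these centres.

**Step 1**
Reactants: 1 1-(2,4,6-trihydroxyphenyl)ethan-1-one
Product: 2 1-[2,4-bis(benzyloxy)-6-hydroxyphenyl]ethan-1-one
Conditions: BnBr (2.1 equiv), K2CO3 (2.2 equiv), DMF, rt
Reagents that add atoms: benzyl bromide, BrCc1ccccc1
Why: Williamson etherification; the hydroxyl that is hydrogen-bonded to the ketone is the least nucleophilic and stays free.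

**Step 2**
Reactants: 2 1-[2,4-bis(benzyloxy)-6-hydroxyphenyl]ethan-1-one
Product: 4 5,7-bis(benzyloxy)-4H-chromen-4-one, via enaminone 3 (not isolated)
Conditions: Me2NCH(OMe)2, toluene, 95 °C; then conc. HCl, CH2Cl2, rt
Reagents that add atoms: N,N-dimethylformamide dimethyl acetal, COC(OC)N(C)C
Why: enaminone formation at the methyl ketone followed by acid-promoted addition–elimination of the phenol (chromone synthesis) closes the pyranone ring of unit A.

**Step 3**
Reactants: 4 5,7-bis(benzyloxy)-4H-chromen-4-one; 5 (4-methoxyphenyl)boronic acid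
Product: 6 (2S)-5,7-bis(benzyloxy)-2-(4-methoxyphenyl)chroman-4-one
Conditions: Pd(OCOCF3)2 (5 mol %), (R)-t-BuPyOx (6 mol %), NH4PF6 (30 mol %), H2O (5 equiv), ClCH2CH2Cl, 60 °C
Reagents that add atoms: none
Why: Pd-catalysed asymmetric conjugate addition of an arylboronic acid to a chromone; the chiral pyridine-oxazoline ligand selects the face of aryl transfer and so sets C-2 (S).

**Step 4**
Reactants: 6 (2S)-5,7-bis(benzyloxy)-2-(4-methoxyphenyl)chroman-4-one
Product: 7 (2S)-5,7-bis(benzyloxy)-2-(4-methoxyphenyl)-4-(trimethylsilyloxy)-2H-chromene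
Conditions: TMSOTf (1.2 equiv), Et3N (1.5 equiv), CH2Cl2, 0 °C
Reagents that add atoms: trimethylsilyl trifluoromethanesulfonate, C[Si](C)(C)OS(=O)(=O)C(F)(F)F
Why: soft enolisation and O-silylation; no free enolate is formed, so retro-oxa-Michael opening cannot scramble C-2.

**Step 5**
Reactants: 8 2-(4-methoxyphenyl)-1-(2,4,6-trihydroxyphenyl)ethan-1-one
Product: 9 1-(2,6-dihydroxy-4-methoxyphenyl)-2-(4-methoxyphenyl)ethan-1-one
Conditions: Me2SO4 (1.0 equiv), K2CO3 (1.0 equiv), acetone, rt
Reagents that add atoms: dimethyl sulfate, COS(=O)(=O)OC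
Why: Williamson O-methylation; the para hydroxyl is the most acidic and is not hydrogen-bonded to the ketone, so it should react first.

**Step 6**
Reactants: 9 1-(2,6-dihydroxy-4-methoxyphenyl)-2-(4-methoxyphenyl)ethan-1-one
Product: 10 1-[2-(benzyloxy)-6-hydroxy-4-methoxyphenyl]-2-(4-methoxyphenyl)ethan-1-one
Conditions: BnBr (1.05 equiv), K2CO3 (1.1 equiv), acetone, 56 °C
Reagents that add atoms: benzyl bromide, BrCc1ccccc1
Why: Williamson etherification; the two ortho hydroxyls are equivalent and, once one is benzylated, the other is locked in the hydrogen bond to the ketone, which should stop the reaction at the mono-ether.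

**Step 7**
Reactants: 10 1-[2-(benzyloxy)-6-hydroxy-4-methoxyphenyl]-2-(4-methoxyphenyl)ethan-1-one
Product: 12 4-(benzyloxy)-6-methoxy-2-(4-methoxyphenyl)-1-benzofuran-3(2H)-one, via α-bromo ketone 11 (not isolated)
Conditions: CuBr2 (2.0 equiv), EtOAc/CHCl3, 70 °C; then NaOAc (3 equiv), EtOH, 50 °C, argon
Reagents that add atoms: none
Why: α-bromination of the enolisable benzyl ketone and 5-exo-tet O-alkylation by the remaining phenol close the furanone ring; C-2 forms racemic, which is harmless because step 12 destroys this centre.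

**Step 8**
Reactants: 12 4-(benzyloxy)-6-methoxy-2-(4-methoxyphenyl)-1-benzofuran-3(2H)-one
Product: 13 4-(benzyloxy)-2-(hydroxymethyl)-6-methoxy-2-(4-methoxyphenyl)-1-benzofuran-3(2H)-one
Conditions: aq. CH2O (37 %, 5 equiv), Et3N (0.1 equiv), THF, 0 °C to rt, argon
Reagents that add atoms: formaldehyde, C=O
Why: base-catalysed aldol addition of the benzofuranone enolate to formaldehyde at carbon builds the quaternary centre (racemic, erased later) with the smallest possible electrophile.

**Step 9**
Reactants: 13 4-(benzyloxy)-2-(hydroxymethyl)-6-methoxy-2-(4-methoxyphenyl)-1-benzofuran-3(2H)-one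
Product: 14 4-(benzyloxy)-6-methoxy-2-(4-methoxyphenyl)-3-oxo-2,3-dihydro-1-benzofuran-2-carbaldehyde
Conditions: DMP (1,1,1-triacetoxy-1,2-benziodoxol-3(1H)-one, 1.2 equiv), CH2Cl2, rt
Reagents that add atoms: none
Why: hypervalent-iodine oxidation of the neopentyl primary alcohol under non-basic conditions, which avoids retro-aldol loss of the one-carbon unit.

**Step 10**
Reactants: 7 (2S)-5,7-bis(benzyloxy)-2-(4-methoxyphenyl)-4-(trimethylsilyloxy)-2H-chromene; 14 4-(benzyloxy)-6-methoxy-2-(4-methoxyphenyl)-3-oxo-2,3-dihydro-1-benzofuran-2-carbaldehyde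
Product: 15 β-hydroxy ketone (aldol adduct of 7 and 14; C-2 S)
Conditions: Sc(OTf)3 (10 mol %), CH2Cl2, −78 °C; then 1 M HCl, THF, 0 °C
Reagents that add atoms: none
Why: Mukaiyama aldol addition to the only non-enolisable, strongly electrophilic carbonyl; the enol ether should attack anti to the C-2 aryl group, but the new centres at C-3 and the carbinol carbon are removed in step 11.

**Step 11**
Reactants: 15 β-hydroxy ketone (aldol adduct of 7 and 14; C-2 S)
Product: 17 (2R,3E)-5,7-bis(benzyloxy)-3-{[4-(benzyloxy)-6-methoxy-2-(4-methoxyphenyl)-3-oxo-2,3-dihydro-1-benzofuran-2-yl]methylidene}-2-(4-methoxyphenyl)chroman-4-one, via mesylate 16 (not isolated)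
Conditions: MsCl (1.5 equiv), Et3N (2 equiv), CH2Cl2, 0 °C; then DBU (2 equiv), rt
Reagents that add atoms: none
Why: mesylation and E1cB elimination through the C-3 enolate give the enone, expected as the E isomer (benzofuranone carbon anti to C-4=O); C-2 keeps its spatial arrangement (the descriptor becomes R only because C-3 now outranks the aryl ring).

**Step 12**
Reactants: 17 (2R,3E)-enone (both epimers at the quaternary benzofuranone carbon)
Product: 19 (2S,2'S,3S,3'S)-5,5',7-tris(benzyloxy)-7'-methoxy-2,2'-bis(4-methoxyphenyl)-[3,3'-bichromane]-4,4'-dione, via tin enolate 18 (not isolated)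
Conditions: Bu3SnH (1.3 equiv, syringe pump), AIBN (0.2 equiv), PhH (5 mM), 80 °C; then AcOH (3 equiv), THF, −78 °C
Reagents that add atoms: none
Why: Proposed new method: Bu3Sn• adds reversibly to the carbonyl oxygen of the enone of unit A to give an allylic O-stannyl ketyl with spin density on C-3'' (the closest known chemistry is the β-carbon cyclisation of allylic O-stannyl ketyls), and this carbon adds to the C-4'' ketone of the benzofuranone, after which the cyclopropyloxy radical opens by β-scission of the old C-2''–C-4'' bond, as in the Dowd–Beckwith ring expansion of α-(halomethyl) β-keto esters. The pyranone ring of unit B therefore closes by a 3-exo-trig radical addition to C=O followed by fragmentation (net 1,2-acyl shift, five- to six-membered), pulled forward by the radical at C-2'', which is benzylic to the 4-methoxyphenyl ring and α to O-1'', and by loss of the crowded quaternary centre. C-3'' is set in the addition: in the planar E-allyl radical the axial 4-methoxyphenyl group on C-2 covers one face, so C-4'' should bond anti to it, and since the quaternary centre is erased and the acyl shift should be reversible at low stannane concentration, both epimers of 17 are expected to drain through the same radical. C-2'' is then set by hydrogen transfer from Bu3SnH anti to the large C-3'' substituent (2'',3''-cis), and C-3 by protonation of tin enolate 18 at −78 °C anti to the axial C-2 aryl group (2,3-cis). The step needs the acyl shift to outrun direct hydrogen transfer to C-3'' and any shift of the aryl group or of the ring oxygen; the neopentyl position of C-3'', syringe-pump addition of the stannane and the greater stabilisation of the O,aryl-substituted radical are relied on for this.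

**Step 13**
Reactants: 19 (2S,2'S,3S,3'S)-5,5',7-tris(benzyloxy)-7'-methoxy-2,2'-bis(4-methoxyphenyl)-[3,3'-bichromane]-4,4'-dione
Product: 20 (2S,2'S,3S,3'S)-5,5',7-trihydroxy-7'-methoxy-2,2'-bis(4-methoxyphenyl)-[3,3'-bichromane]-4,4'-dione
Conditions: H2 (1 atm), Pd/C (10 %), EtOAc/MeOH, rt
Reagents that add atoms: none
Why: hydrogenolysis of the three benzyl ethers under neutral conditions; no base or strong acid is present, so the epimerisable cis C-3/C-3'' centres and the ring-openable C-2/C-2'' centres should be untouched.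

**Compound list**

1 | 1-(2,4,6-trihydroxyphenyl)ethan-1-one | CC(=O)c1c(O)cc(O)cc1O | starting material
2 | 1-[2,4-bis(benzyloxy)-6-hydroxyphenyl]ethan-1-one | CC(=O)c1c(O)cc(OCc2ccccc2)cc1OCc1ccccc1 | intermediate
3 | (E)-1-[2,4-bis(benzyloxy)-6-hydroxyphenyl]-3-(dimethylamino)prop-2-en-1-one | CN(C)/C=C/C(=O)c1c(O)cc(OCc2ccccc2)cc1OCc1ccccc1 | intermediate
4 | 5,7-bis(benzyloxy)-4H-chromen-4-one | O=c1ccoc2cc(OCc3ccccc3)cc(OCc3ccccc3)c12 | intermediate
5 | (4-methoxyphenyl)boronic acid | COc1ccc(B(O)O)cc1 | starting material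
6 | (2S)-5,7-bis(benzyloxy)-2-(4-methoxyphenyl)chroman-4-one | COc1ccc([C@H]2Oc3cc(OCc4ccccc4)cc(OCc4ccccc4)c3C(=O)C2)cc1 | intermediate
7 | (2S)-5,7-bis(benzyloxy)-2-(4-methoxyphenyl)-4-(trimethylsilyloxy)-2H-chromene | COc1ccc([C@H]2Oc3cc(OCc4ccccc4)cc(OCc4ccccc4)c3C(O[Si](C)(C)C)=C2)cc1 | intermediate
8 | 2-(4-methoxyphenyl)-1-(2,4,6-trihydroxyphenyl)ethan-1-one | COc1ccc(CC(=O)c2c(O)cc(O)cc2O)cc1 | starting material
9 | 1-(2,6-dihydroxy-4-methoxyphenyl)-2-(4-methoxyphenyl)ethan-1-one | COc1ccc(CC(=O)c2c(O)cc(OC)cc2O)cc1 | intermediate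
10 | 1-[2-(benzyloxy)-6-hydroxy-4-methoxyphenyl]-2-(4-methoxyphenyl)ethan-1-one | COc1ccc(CC(=O)c2c(O)cc(OC)cc2OCc2ccccc2)cc1 | intermediate
11 | 2-bromo-1-[2-(benzyloxy)-6-hydroxy-4-methoxyphenyl]-2-(4-methoxyphenyl)ethan-1-one (racemic) | COc1ccc(C(Br)C(=O)c2c(O)cc(OC)cc2OCc2ccccc2)cc1 | intermediate
12 | 4-(benzyloxy)-6-methoxy-2-(4-methoxyphenyl)-1-benzofuran-3(2H)-one (racemic) | COc1ccc(C2Oc3cc(OC)cc(OCc4ccccc4)c3C2=O)cc1 | intermediate
13 | 4-(benzyloxy)-2-(hydroxymethyl)-6-methoxy-2-(4-methoxyphenyl)-1-benzofuran-3(2H)-one (racemic) | COc1ccc(C2(CO)Oc3cc(OC)cc(OCc4ccccc4)c3C2=O)cc1 | intermediate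
14 | 4-(benzyloxy)-6-methoxy-2-(4-methoxyphenyl)-3-oxo-2,3-dihydro-1-benzofuran-2-carbaldehyde (racemic) | COc1ccc(C2(C=O)Oc3cc(OC)cc(OCc4ccccc4)c3C2=O)cc1 | intermediate
15 | (2S)-5,7-bis(benzyloxy)-3-{[4-(benzyloxy)-6-methoxy-2-(4-methoxyphenyl)-3-oxo-2,3-dihydro-1-benzofuran-2-yl](hydroxy)methyl}-2-(4-methoxyphenyl)chroman-4-one (mixture at C-3, the carbinol carbon and the quaternary carbon) | COc1ccc([C@H]2Oc3cc(OCc4ccccc4)cc(OCc4ccccc4)c3C(=O)C2C(O)C2(c3ccc(OC)cc3)Oc3cc(OC)cc(OCc4ccccc4)c3C2=O)cc1 | intermediate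
16 | methanesulfonate of 15 (same stereochemical mixture) | COc1ccc([C@H]2Oc3cc(OCc4ccccc4)cc(OCc4ccccc4)c3C(=O)C2C(OS(C)(=O)=O)C2(c3ccc(OC)cc3)Oc3cc(OC)cc(OCc4ccccc4)c3C2=O)cc1 | intermediate
17 | (2R,3E)-5,7-bis(benzyloxy)-3-{[4-(benzyloxy)-6-methoxy-2-(4-methoxyphenyl)-3-oxo-2,3-dihydro-1-benzofuran-2-yl]methylidene}-2-(4-methoxyphenyl)chroman-4-one (C-2 spatially as in 6; both epimers at the quaternary carbon) | COc1ccc([C@H]2Oc3cc(OCc4ccccc4)cc(OCc4ccccc4)c3C(=O)/C2=C/C2(c3ccc(OC)cc3)Oc3cc(OC)cc(OCc4ccccc4)c3C2=O)cc1 | intermediate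
18 | tributylstannyl enol ether of 19 at O-4 (C-3=C-4 double bond; C-2 spatially as in 6, C-2'' and C-3'' as in 19) | COc1ccc([C@H]2Oc3cc(OCc4ccccc4)cc(OCc4ccccc4)c3C(O[Sn](CCCC)(CCCC)CCCC)=C2[C@@H]2C(=O)c3c(OCc4ccccc4)cc(OC)cc3O[C@@H]2c2ccc(OC)cc2)cc1 | intermediate
19 | (2S,2'S,3S,3'S)-5,5',7-tris(benzyloxy)-7'-methoxy-2,2'-bis(4-methoxyphenyl)-[3,3'-bichromane]-4,4'-dione | COc1ccc([C@H]2Oc3cc(OCc4ccccc4)cc(OCc4ccccc4)c3C(=O)[C@H]2[C@@H]2C(=O)c3c(OCc4ccccc4)cc(OC)cc3O[C@@H]2c2ccc(OC)cc2)cc1 | intermediate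
20 | (2S,2'S,3S,3'S)-5,5',7-trihydroxy-7'-methoxy-2,2'-bis(4-methoxyphenyl)-[3,3'-bichromane]-4,4'-dione | COc1ccc([C@H]2Oc3cc(O)cc(O)c3C(=O)[C@H]2[C@@H]2C(=O)c3c(O)cc(OC)cc3O[C@@H]2c2ccc(OC)cc2)cc1 | target

**Summary**

Total step count: 13. Longest linear sequence: 9 steps (steps 5–13, from 8 to 20).

Steps most likely to fail:

Step 12 (proposed new method). The stabilised allylic radical may take hydrogen at C-3'' before the acyl shift (plain conjugate reduction). The ring oxygen or the aryl group may migrate instead of the acyl group. The facial selectivity of the 3-exo attack may be poor. The fallback sets out from 17 and uses a discrete, unstabilised radical precursor. Benzeneselenol (cat. Et3N, CH2Cl2, 0 °C) is added 1,4 to the enone; protonation of the enol anti to the C-2 aryl group sets C-3 and gives the β-(phenylselanyl) ketone F1. Bu3SnH/AIBN in refluxing benzene at high dilution then generates the secondary C-3'' radical in the classical way, which undergoes the Dowd–Beckwith ring expansion and is reduced at C-2''. This comes back to the route at 19.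

Step 10. The hindered, non-enolisable β-keto aldehyde 14 may be hydrated or lose its formyl group under Lewis acid, or add too slowly at the neopentyl carbonyl. The fallback sets out from 7 and 12 and builds the one-carbon link from an orthoformate, so that 13–16 are not needed. Enol ether 7 and HC(OMe)3 with catalytic TMSOTf give the β-keto acetal F2. Benzofuranone 12 is silylated (TBSOTf, Et3N) to the 3-silyloxybenzofuran F3. TMSOTf-promoted Mukaiyama-type addition of F3 to the oxocarbenium ion from F2 gives the β-methoxy ketone F4, and DBU eliminates methanol. This comes back to the route at 17.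

Step 7. Bromination of the very electron-rich phenolic ring may compete with α-bromination, and the enolisable 2-aryl benzofuranone may oxidise in air under the basic cyclisation. The fallback sets out from 10 and avoids electrophilic halogen. Diazo transfer (4-acetamidobenzenesulfonyl azide, DBU, MeCN) gives the α-diazo ketone F5, and Rh2(OAc)4-catalysed intramolecular O–H insertion of the carbene into the phenol closes the furanone ring under neutral conditions. This comes back to the route at 12.

**Further compounds**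

F1 | step 12 | (2S)-5,7-bis(benzyloxy)-3-{[4-(benzyloxy)-6-methoxy-2-(4-methoxyphenyl)-3-oxo-2,3-dihydro-1-benzofuran-2-yl](phenylselanyl)methyl}-2-(4-methoxyphenyl)chroman-4-one | COc1ccc([C@H]2Oc3cc(OCc4ccccc4)cc(OCc4ccccc4)c3C(=O)C2C([Se]c2ccccc2)C2(c3ccc(OC)cc3)Oc3cc(OC)cc(OCc4ccccc4)c3C2=O)cc1
F2 | step 10 | (2S)-5,7-bis(benzyloxy)-3-(dimethoxymethyl)-2-(4-methoxyphenyl)chroman-4-one | COc1ccc([C@H]2Oc3cc(OCc4ccccc4)cc(OCc4ccccc4)c3C(=O)C2C(OC)OC)cc1
F3 | step 10 | {[4-(benzyloxy)-6-methoxy-2-(4-methoxyphenyl)-1-benzofuran-3-yl]oxy}(tert-butyl)dimethylsilane | COc1ccc(-c2oc3cc(OC)cc(OCc4ccccc4)c3c2O[Si](C)(C)C(C)(C)C)cc1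
F4 | step 10 | (2S)-5,7-bis(benzyloxy)-3-{[4-(benzyloxy)-6-methoxy-2-(4-methoxyphenyl)-3-oxo-2,3-dihydro-1-benzofuran-2-yl](methoxy)methyl}-2-(4-methoxyphenyl)chroman-4-one | COc1ccc([C@H]2Oc3cc(OCc4ccccc4)cc(OCc4ccccc4)c3C(=O)C2C(OC)C2(c3ccc(OC)cc3)Oc3cc(OC)cc(OCc4ccccc4)c3C2=O)cc1
F5 | step 7 | 1-[2-(benzyloxy)-6-hydroxy-4-methoxyphenyl]-2-diazo-2-(4-methoxyphenyl)ethan-1-one | COc1ccc(C(=[N+]=[N-])C(=O)c2c(O)cc(OC)cc2OCc2ccccc2)cc1
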